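**Retrosynthetic overview**

1. Target 25 ⇐ lactone 21 (PMB ether on O15, TBS ethers on O14 and O8) by late exchange of protecting groups for the C15 acetate and C14 isobutyrate, with the free C8 hydroxyl unveiled last.
2. 21 ⇐ acyclic enal propargylic mesylate 17 in one flask: ring bond C6–C7 by palladium/InI umpolung allenylation (ten-membered carbocycle), then C11–C12 and O6–C12 by CO (α-methylene lactone).
3. Enabling feature: C7 lies between the oxygen-bearing C6 and C8 and carries C11(=C13). Read as a 6-hydroxy-7-ethynyl unit, this array is both the adduct of an allenylmetal (C13=C11=C7) with the C6 aldehyde and a cyclocarbonylation substrate (O6 + CO + C11≡C13), so the carbocycle C1–C10 and the lactone ring (O, C6, C7, C11, C12) can be closed together.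
4. 17 ⇐ Horner–Wadsworth–Emmons union at C1=C10 of aldehyde 7 (C1–C6, C15; from but-2-yne-1,4-diol by Z-vinyl iodide and Negishi coupling) with phosphono lactone 11 (C7–C10, C14, ethynyl; from Sharpless kinetic resolution of pent-1-en-4-yn-3-ol).
5. Ring order: a temporary butyrolactone carrying C14 and O8 (formed in step 8, opened in step 10), then the ten-membered carbocycle and the α-methylene-γ-lactone together (step 15).

Key step: step 15

Remark: atoms carry germacrane numbers (ring C1–C10; C11, C12, C13 = lactone α-carbon, carbonyl carbon and methylene; C14 on C10, C15 on C4); the structure is taken as 6R,7R,8R with the ring carbons cis across both ring double bonds (E by CIP, because CH2O outranks ring CH2).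

Abbreviations: PMB = 4-methoxybenzyl; TES = triethylsilyl; TBS = tert-butyldimethylsilyl; MOP = 2-methoxypropan-2-yl.

**Step 1**
Reactants: 1 but-2-yne-1,4-diol
Product: 2 4-(PMB-oxy)but-2-yn-1-ol
Conditions: NaH (1 equiv), 4-methoxybenzyl chloride (1 equiv), Bu4NI (cat.), 1 (3 equiv), THF–DMF, 0 °C to rt
Reagents that add atoms: 4-methoxybenzyl chloride, COc1ccc(CCl)cc1
Why: Williamson etherification of the mono-alkoxide of the symmetrical diol used in excess should give the mono-ether, which tells the later O15 (ether) from the later O6 (free hydroxyl).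

**Step 2**
Reactants: 2 4-(PMB-oxy)but-2-yn-1-ol
Product: 4 (2Z)-3-iodo-4-(PMB-oxy)but-2-en-1-ol, via cyclic vinylalanate 3 (not isolated)
Conditions: NaAlH2(OCH2CH2OMe)2 (1.5 equiv), THF, 0 °C to rt; EtOAc; then I2, −78 to 0 °C
Reagents that add atoms: iodine, II
Why: hydroxyl-directed trans-hydroalumination puts aluminium on the carbon distal to the free hydroxyl and cis to it, and iodinolysis with retention should give the Z iodide, which fixes the C4=C5 geometry (C15 trans to C6).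

**Step 3**
Reactants: 4 (2Z)-3-iodo-4-(PMB-oxy)but-2-en-1-ol
Product: 5 (2Z)-3-iodo-4-(PMB-oxy)-1-(TES-oxy)but-2-ene
Conditions: TESCl, imidazole, CH2Cl2, 0 °C
Reagents that add atoms: chlorotriethylsilane, CC[Si](Cl)(CC)CC
Why: standard silylation masks O6 with a group that withstands organozinc, hydride and base but is removed by mild acid in step 12.

**Step 4**
Reactants: 5 (2Z)-3-iodo-4-(PMB-oxy)-1-(TES-oxy)but-2-ene
Product: 6 ethyl (4E)-4-[(PMB-oxy)methyl]-6-(TES-oxy)hex-4-enoate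
Conditions: BrZnCH2CH2CO2Et (0.5 M in THF, 1.5 equiv), Pd(PPh3)4 (5 mol %), THF–DMA, 40 °C
Reagents that add atoms: (3-ethoxy-3-oxopropyl)zinc bromide, CCOC(=O)CC[Zn]Br
Why: Negishi sp2–sp3 coupling of the zinc homoenolate proceeds with retention at the vinyl iodide, so C3 should end up cis to C6 as the ring requires.

**Step 5**
Reactants: 6 ethyl (4E)-4-[(PMB-oxy)methyl]-6-(TES-oxy)hex-4-enoate
Product: 7 (4E)-4-[(PMB-oxy)methyl]-6-(TES-oxy)hex-4-enal
Conditions: i-Bu2AlH (1.05 equiv), CH2Cl2, −78 °C; aq. potassium sodium tartrate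
Reagents that add atoms: none
Why: partial reduction of the ester at low temperature stops at the aluminium hemiacetal, which should release the C1 aldehyde on work-up.

**Step 6**
Reactants: 8 rac-pent-1-en-4-yn-3-ol
Product: 9 (1S)-1-[(2R)-oxiran-2-yl]prop-2-yn-1-ol
Conditions: Ti(OiPr)4 (10 mol %), L-(+)-diisopropyl tartrate (12 mol %), t-BuOOH (0.55 equiv), 4 Å MS, CH2Cl2, −20 °C
Reagents that add atoms: tert-butyl hydroperoxide, CC(C)(C)OO
Why: Sharpless kinetic resolution with the L-(+)-tartrate should epoxidise the (R)-carbinol fast on the face that gives the erythro epoxy alcohol, which sets C7 (S) and C8 (R), while the (S)-enynol remains and is separated.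

**Step 7**
Reactants: 9 (1S)-1-[(2R)-oxiran-2-yl]prop-2-yn-1-ol
Product: 10 (2R)-2-[(1S)-1-(MOP-oxy)prop-2-yn-1-yl]oxirane
Conditions: 2-methoxypropene (3 equiv), PPTS (2 mol %), CH2Cl2, 0 °C; Et3N
Reagents that add atoms: 2-methoxypropene, COC(C)=C
Why: acid-catalysed addition of the alcohol to the enol ether gives an achiral mixed ketal that cannot migrate and blocks Payne rearrangement under the basic conditions of step 8.

**Step 8**
Reactants: 10 (2R)-2-[(1S)-1-(MOP-oxy)prop-2-yn-1-yl]oxirane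
Product: 11 diethyl {(5R)-5-[(1S)-1-(MOP-oxy)prop-2-yn-1-yl]-2-oxooxolan-3-yl}phosphonate (both C3 epimers)
Conditions: triethyl phosphonoacetate (1.3 equiv), NaH (1.25 equiv), THF, 0 °C; then 10, 65 °C; AcOH
Reagents that add atoms: triethyl phosphonoacetate, CCOC(=O)CP(=O)(OCC)OCC
Why: the stabilised phosphonoacetate carbanion opens the epoxide at its CH2 terminus (C9) and the liberated C8 alkoxide lactonises onto the ester, a known route to α-phosphono-γ-butyrolactones that leaves C8 untouched and stores C14 and O8 in a temporary ring.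

**Step 9**
Reactants: 11 diethyl {(5R)-5-[(1S)-1-(MOP-oxy)prop-2-yn-1-yl]-2-oxooxolan-3-yl}phosphonate; 7 (4E)-4-[(PMB-oxy)methyl]-6-(TES-oxy)hex-4-enal
Product: 12 (3E,5R)-3-{(4E)-4-[(PMB-oxy)methyl]-6-(TES-oxy)hex-4-en-1-ylidene}-5-[(1S)-1-(MOP-oxy)prop-2-yn-1-yl]oxolan-2-one
Conditions: LiCl, DBU, MeCN, 0 °C to rt
Reagents that add atoms: none
Why: Horner–Wadsworth–Emmons olefination of the α-phosphono lactone under mild LiCl/DBU conditions should favour the E-alkylidene lactone, which sets the C1=C10 geometry (C14 trans to C2, C9 cis to C2).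

**Step 10**
Reactants: 12 (3E,5R)-3-{(4E)-4-[(PMB-oxy)methyl]-6-(TES-oxy)hex-4-en-1-ylidene}-5-[(1S)-1-(MOP-oxy)prop-2-yn-1-yl]oxolan-2-one
Product: 13 (3S,4R,6E,10E)-6-(hydroxymethyl)-3-(MOP-oxy)-10-[(PMB-oxy)methyl]-12-(TES-oxy)dodeca-6,10-dien-1-yn-4-ol
Conditions: i-Bu2AlH (4 equiv), CH2Cl2, −78 to 0 °C; aq. potassium sodium tartrate
Reagents that add atoms: none
Why: 1,2-reduction of the α-alkylidene lactone by excess aluminium hydride opens the temporary ring to the allylic C14 alcohol and the C8 alcohol without touching the alkene geometry.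

**Step 11**
Reactants: 13 (3S,4R,6E,10E)-6-(hydroxymethyl)-3-(MOP-oxy)-10-[(PMB-oxy)methyl]-12-(TES-oxy)dodeca-6,10-dien-1-yn-4-ol
Product: 14 (3S,4R,6E,10E)-3-(MOP-oxy)-10-[(PMB-oxy)methyl]-4-(TBS-oxy)-6-[(TBS-oxy)methyl]-12-(TES-oxy)dodeca-6,10-dien-1-yne
Conditions: TBSCl (3 equiv), imidazole, DMAP (cat.), DMF, 40 °C
Reagents that add atoms: tert-butyldimethylsilyl chloride, CC(C)(C)[Si](C)(C)Cl
Why: silylation of both hydroxyls under base (no silyl triflate, so the ketal survives) protects O14 and O8 for the key step.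

**Step 12**
Reactants: 14 (3S,4R,6E,10E)-3-(MOP-oxy)-10-[(PMB-oxy)methyl]-4-(TBS-oxy)-6-[(TBS-oxy)methyl]-12-(TES-oxy)dodeca-6,10-dien-1-yne
Product: 15 (2E,6E,9R,10S)-3-[(PMB-oxy)methyl]-9-(TBS-oxy)-7-[(TBS-oxy)methyl]dodeca-2,6-dien-11-yne-1,10-diol
Conditions: PPTS (0.2 equiv), MeOH–CH2Cl2 (1:1), 0 °C
Reagents that add atoms: none
Why: mild acid methanolysis should cleave the primary TES ether and the MOP ketal far faster than the TBS ethers, freeing O6 and O7 only.

**Step 13**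
Reactants: 15 (2E,6E,9R,10S)-3-[(PMB-oxy)methyl]-9-(TBS-oxy)-7-[(TBS-oxy)methyl]dodeca-2,6-dien-11-yne-1,10-diol
Product: 16 (2E,6E,9R,10S)-10-hydroxy-3-[(PMB-oxy)methyl]-9-(TBS-oxy)-7-[(TBS-oxy)methyl]dodeca-2,6-dien-11-ynal
Conditions: TEMPO (10 mol %), PhI(OAc)2 (1.2 equiv), CH2Cl2, rt
Reagents that add atoms: none
Why: oxoammonium oxidation is selective for the primary allylic alcohol over the secondary propargylic one and should give the C6 enal without moving the 4,5-double bond.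

**Step 14**
Reactants: 16 (2E,6E,9R,10S)-10-hydroxy-3-[(PMB-oxy)methyl]-9-(TBS-oxy)-7-[(TBS-oxy)methyl]dodeca-2,6-dien-11-ynal
Product: 17 (3S,4R,6E,10E)-12-oxo-10-[(PMB-oxy)methyl]-4-(TBS-oxy)-6-[(TBS-oxy)methyl]dodeca-6,10-dien-1-yn-3-yl methanesulfonate
Conditions: MsCl (1.2 equiv), Et3N (1.5 equiv), CH2Cl2, −40 °C; used without chromatography
Reagents that add atoms: methanesulfonyl chloride, CS(Cl)(=O)=O
Why: O-sulfonylation of the propargylic alcohol occurs with retention and installs the leaving group that activates C7 for the umpolung.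

**Step 15**
Reactants: 17 (3S,4R,6E,10E)-12-oxo-10-[(PMB-oxy)methyl]-4-(TBS-oxy)-6-[(TBS-oxy)methyl]dodeca-6,10-dien-1-yn-3-yl methanesulfonate
Product: 21 (3aS,4R,6E,10E,11aR)-3-methylidene-10-[(PMB-oxy)methyl]-4-(TBS-oxy)-6-[(TBS-oxy)methyl]-3a,4,5,8,9,11a-hexahydrocyclodeca[b]furan-2(3H)-one, via allenylindium 18 (not isolated), via indium alkoxide 19 (not isolated), via macrocyclic alkynol 20 (not isolated)
Conditions: Pd(dppf)Cl2 (5 mol %), InI (1.5 equiv), THF–HMPA (3:1), 25 °C, 17 added over 10 h (final 2 mM); then AcOH (2 equiv), PdI2 (10 mol %), PBu3 (20 mol %), MeCN, CO (3 atm), 60 °C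
Reagents that add atoms: carbon monoxide, [C-]#[O+]
Why: Proposed new method: zerovalent palladium ionises the 7S propargylic mesylate by anti SN2′ attack, InI turns the allenylpalladium into the aS allenylindium 18 with retention, and its closed six-membered SE2′ transition state onto the tethered enal closes the ten-membered carbocycle by bonding C7 to C6; after AcOH frees alkynol 20, PdI2/PBu3 and CO convert O6 into an alkoxycarbonylpalladium whose 5-exo-dig syn insertion into the ethynyl group forms the C11–C12 bond and closes the lactone, and protonolysis of the vinylpalladium leaves the C13 methylene. The closest known reactions are the palladium/InI umpolung addition of enantioenriched propargylic mesylates to aldehydes, the palladium/Et2Zn umpolung allylation that closes ten-membered germacrane rings, and the PdI2/phosphine cyclocarbonylation of 2-ethynyl alkanols to α-methylene-γ-butyrolactones; what is new is their union in one flask and the macrocyclic propargylic case. C7 is set by chirality transfer from the mesylate (anti SN2′ then syn SE2′, net inversion), and C6 by the chair-like cyclic transition state that keeps the enal chain anti to the C8 branch, which is the anti adduct and hence the trans ring fusion. The step needs γ-attack of the allenylindium (homopropargylic, not allenic, alcohol), 1,2-addition to the enal without loss of the 4,5-geometry, and lactonisation through O6 only; the γ-substituted allenylindium, the near-neutral medium and the silyl ether on O8 secure these. Slow addition holds the substrate dilute against oligomerisation, and CO is admitted only after the allenylation so that the allenylpalladium is not carbonylated.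

**Step 16**
Reactants: 21 (3aS,4R,6E,10E,11aR)-3-methylidene-10-[(PMB-oxy)methyl]-4-(TBS-oxy)-6-[(TBS-oxy)methyl]-3a,4,5,8,9,11a-hexahydrocyclodeca[b]furan-2(3H)-one
Product: 22 (3aS,4R,6E,10E,11aR)-10-(hydroxymethyl)-3-methylidene-4-(TBS-oxy)-6-[(TBS-oxy)methyl]-3a,4,5,8,9,11a-hexahydrocyclodeca[b]furan-2(3H)-one
Conditions: DDQ (1.3 equiv), CH2Cl2–pH 7 buffer (10:1), 0 °C to rt
Reagents that add atoms: none
Why: oxidative cleavage of the electron-rich benzyl ether by DDQ is neutral and should spare the silyl ethers and the α-methylene lactone.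

**Step 17**
Reactants: 22 (3aS,4R,6E,10E,11aR)-10-(hydroxymethyl)-3-methylidene-4-(TBS-oxy)-6-[(TBS-oxy)methyl]-3a,4,5,8,9,11a-hexahydrocyclodeca[b]furan-2(3H)-one
Product: 23 {(3aS,4R,6E,10E,11aR)-3-methylidene-2-oxo-4-(TBS-oxy)-6-[(TBS-oxy)methyl]-2,3,3a,4,5,8,9,11a-octahydrocyclodeca[b]furan-10-yl}methyl acetate
Conditions: Ac2O, pyridine, DMAP (cat.), CH2Cl2, 0 °C
Reagents that add atoms: acetic anhydride, CC(=O)OC(C)=O
Why: standard acylation of the only free hydroxyl installs the C15 acetate.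

**Step 18**
Reactants: 23 {(3aS,4R,6E,10E,11aR)-3-methylidene-2-oxo-4-(TBS-oxy)-6-[(TBS-oxy)methyl]-2,3,3a,4,5,8,9,11a-octahydrocyclodeca[b]furan-10-yl}methyl acetate
Product: 24 {(3aR,4R,6E,10E,11aR)-4-hydroxy-6-(hydroxymethyl)-3-methylidene-2-oxo-2,3,3a,4,5,8,9,11a-octahydrocyclodeca[b]furan-10-yl}methyl acetate
Conditions: HF·pyridine, pyridine, THF, 0 °C to rt
Reagents that add atoms: none
Why: fluoride-mediated desilylation under buffered acidic conditions removes both TBS groups without acyl migration or attack on the α-methylene lactone.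

**Step 19**
Reactants: 24 {(3aR,4R,6E,10E,11aR)-4-hydroxy-6-(hydroxymethyl)-3-methylidene-2-oxo-2,3,3a,4,5,8,9,11a-octahydrocyclodeca[b]furan-10-yl}methyl acetate
Product: 25 {(3aR,4R,6E,10E,11aR)-10-(acetoxymethyl)-4-hydroxy-3-methylidene-2-oxo-2,3,3a,4,5,8,9,11a-octahydrocyclodeca[b]furan-6-yl}methyl 2-methylpropanoate
Conditions: isobutyryl chloride (1.1 equiv), 2,4,6-collidine, CH2Cl2, −78 to −40 °C
Reagents that add atoms: isobutyryl chloride, CC(C)C(Cl)=O
Why: acid chloride with a hindered pyridine base at low temperature should acylate the primary allylic C14 hydroxyl in preference to the hindered secondary C8 hydroxyl, completing the target.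

**Compound list**

1 | but-2-yne-1,4-diol | OCC#CCO | starting material
2 | 4-(PMB-oxy)but-2-yn-1-ol | COc1ccc(COCC#CCO)cc1 | intermediate
3 | sodium 2,2-bis(2-methoxyethoxy)-3-[(PMB-oxy)methyl]-2,5-dihydro-1,2-oxaaluminol-2-uide (cyclic vinylalanate) | [Na+].COCCO[Al-]1(OCCOC)OCC=C1COCc1ccc(OC)cc1 | intermediate
4 | (2Z)-3-iodo-4-(PMB-oxy)but-2-en-1-ol | OC/C=C(I)/COCc1ccc(OC)cc1 | intermediate
5 | (2Z)-3-iodo-4-(PMB-oxy)-1-(TES-oxy)but-2-ene | CC[Si](CC)(CC)OC/C=C(I)/COCc1ccc(OC)cc1 | intermediate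
6 | ethyl (4E)-4-[(PMB-oxy)methyl]-6-(TES-oxy)hex-4-enoate | CCOC(=O)CC/C(COCc1ccc(OC)cc1)=C\CO[Si](CC)(CC)CC | intermediate
7 | (4E)-4-[(PMB-oxy)methyl]-6-(TES-oxy)hex-4-enal | O=CCC/C(COCc1ccc(OC)cc1)=C\CO[Si](CC)(CC)CC | intermediate
8 | rac-pent-1-en-4-yn-3-ol | C=CC(O)C#C | starting material
9 | (1S)-1-[(2R)-oxiran-2-yl]prop-2-yn-1-ol | C#C[C@H](O)[C@H]1CO1 | intermediate
10 | (2R)-2-[(1S)-1-(MOP-oxy)prop-2-yn-1-yl]oxirane | C#C[C@H](OC(C)(C)OC)[C@H]1CO1 | intermediate
11 | diethyl {(5R)-5-[(1S)-1-(MOP-oxy)prop-2-yn-1-yl]-2-oxooxolan-3-yl}phosphonate (both C3 epimers) | C#C[C@H](OC(C)(C)OC)[C@H]1CC(C(=O)O1)P(=O)(OCC)OCC | intermediate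
12 | (3E,5R)-3-{(4E)-4-[(PMB-oxy)methyl]-6-(TES-oxy)hex-4-en-1-ylidene}-5-[(1S)-1-(MOP-oxy)prop-2-yn-1-yl]oxolan-2-one | C#C[C@H](OC(C)(C)OC)[C@H]1C/C(=C\CC/C(COCc2ccc(OC)cc2)=C\CO[Si](CC)(CC)CC)C(=O)O1 | intermediate
13 | (3S,4R,6E,10E)-6-(hydroxymethyl)-3-(MOP-oxy)-10-[(PMB-oxy)methyl]-12-(TES-oxy)dodeca-6,10-dien-1-yn-4-ol | C#C[C@H](OC(C)(C)OC)[C@H](O)C/C(CO)=C\CC/C(COCc1ccc(OC)cc1)=C\CO[Si](CC)(CC)CC | intermediate
14 | (3S,4R,6E,10E)-3-(MOP-oxy)-10-[(PMB-oxy)methyl]-4-(TBS-oxy)-6-[(TBS-oxy)methyl]-12-(TES-oxy)dodeca-6,10-dien-1-yne | C#C[C@H](OC(C)(C)OC)[C@H](O[Si](C)(C)C(C)(C)C)C/C(CO[Si](C)(C)C(C)(C)C)=C\CC/C(COCc1ccc(OC)cc1)=C\CO[Si](CC)(CC)CC | intermediate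
15 | (2E,6E,9R,10S)-3-[(PMB-oxy)methyl]-9-(TBS-oxy)-7-[(TBS-oxy)methyl]dodeca-2,6-dien-11-yne-1,10-diol | C#C[C@H](O)[C@H](O[Si](C)(C)C(C)(C)C)C/C(CO[Si](C)(C)C(C)(C)C)=C\CC/C(COCc1ccc(OC)cc1)=C\CO | intermediate
16 | (2E,6E,9R,10S)-10-hydroxy-3-[(PMB-oxy)methyl]-9-(TBS-oxy)-7-[(TBS-oxy)methyl]dodeca-2,6-dien-11-ynal | C#C[C@H](O)[C@H](O[Si](C)(C)C(C)(C)C)C/C(CO[Si](C)(C)C(C)(C)C)=C\CC/C(COCc1ccc(OC)cc1)=C\C=O | intermediate
17 | (3S,4R,6E,10E)-12-oxo-10-[(PMB-oxy)methyl]-4-(TBS-oxy)-6-[(TBS-oxy)methyl]dodeca-6,10-dien-1-yn-3-yl methanesulfonate | C#C[C@H](OS(C)(=O)=O)[C@H](O[Si](C)(C)C(C)(C)C)C/C(CO[Si](C)(C)C(C)(C)C)=C\CC/C(COCc1ccc(OC)cc1)=C\C=O | intermediate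
18 | (aS)-iodo(methanesulfonato){(4R,6E,10E)-12-oxo-10-[(PMB-oxy)methyl]-4-(TBS-oxy)-6-[(TBS-oxy)methyl]dodeca-1,2,6,10-tetraen-1-yl}indium (allenylindium; axial configuration aS, given in the name) | CS(=O)(=O)O[In](I)C=C=C[C@H](O[Si](C)(C)C(C)(C)C)C/C(CO[Si](C)(C)C(C)(C)C)=C\CC/C(COCc1ccc(OC)cc1)=C\C=O | intermediate
19 | iodo(methanesulfonato)indium alkoxide of 20 | CS(=O)(=O)O[In](I)O[C@@H]1/C=C(/COCc2ccc(OC)cc2)CC/C=C(/CO[Si](C)(C)C(C)(C)C)C[C@@H](O[Si](C)(C)C(C)(C)C)[C@H]1C#C | intermediate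
20 | (1R,2E,6E,9R,10S)-10-ethynyl-3-[(PMB-oxy)methyl]-9-(TBS-oxy)-7-[(TBS-oxy)methyl]cyclodeca-2,6-dien-1-ol | O[C@@H]1/C=C(/COCc2ccc(OC)cc2)CC/C=C(/CO[Si](C)(C)C(C)(C)C)C[C@@H](O[Si](C)(C)C(C)(C)C)[C@H]1C#C | intermediate
21 | (3aS,4R,6E,10E,11aR)-3-methylidene-10-[(PMB-oxy)methyl]-4-(TBS-oxy)-6-[(TBS-oxy)methyl]-3a,4,5,8,9,11a-hexahydrocyclodeca[b]furan-2(3H)-one | C=C1C(=O)O[C@@H]2/C=C(/COCc3ccc(OC)cc3)CC/C=C(/CO[Si](C)(C)C(C)(C)C)C[C@@H](O[Si](C)(C)C(C)(C)C)[C@@H]12 | intermediate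
22 | (3aS,4R,6E,10E,11aR)-10-(hydroxymethyl)-3-methylidene-4-(TBS-oxy)-6-[(TBS-oxy)methyl]-3a,4,5,8,9,11a-hexahydrocyclodeca[b]furan-2(3H)-one | C=C1C(=O)O[C@@H]2/C=C(/CO)CC/C=C(/CO[Si](C)(C)C(C)(C)C)C[C@@H](O[Si](C)(C)C(C)(C)C)[C@@H]12 | intermediate
23 | {(3aS,4R,6E,10E,11aR)-3-methylidene-2-oxo-4-(TBS-oxy)-6-[(TBS-oxy)methyl]-2,3,3a,4,5,8,9,11a-octahydrocyclodeca[b]furan-10-yl}methyl acetate | C=C1C(=O)O[C@@H]2/C=C(/COC(C)=O)CC/C=C(/CO[Si](C)(C)C(C)(C)C)C[C@@H](O[Si](C)(C)C(C)(C)C)[C@@H]12 | intermediate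
24 | {(3aR,4R,6E,10E,11aR)-4-hydroxy-6-(hydroxymethyl)-3-methylidene-2-oxo-2,3,3a,4,5,8,9,11a-octahydrocyclodeca[b]furan-10-yl}methyl acetate | C=C1C(=O)O[C@@H]2/C=C(/COC(C)=O)CC/C=C(/CO)C[C@@H](O)[C@@H]12 | intermediate
25 | {(3aR,4R,6E,10E,11aR)-10-(acetoxymethyl)-4-hydroxy-3-methylidene-2-oxo-2,3,3a,4,5,8,9,11a-octahydrocyclodeca[b]furan-6-yl}methyl 2-methylpropanoate | C=C1C(=O)O[C@@H]2/C=C(/COC(C)=O)CC/C=C(/COC(=O)C(C)C)C[C@@H](O)[C@@H]12 | target

**Totals and risks**

Total step count: 19. Longest linear sequence: 16 steps (steps 1–5, then 9–19); the second branch (steps 6–8) joins at step 9.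

Steps most likely to fail:

Step 15 (proposed new method). The allenyl metal may be carbonylated or protonated before it reaches the aldehyde, oligomerisation may outrun ten-membered ring closure, facial selectivity at C6 may be poor in the constrained cyclic transition state, the enal double bond may isomerise, or the allylic C6 alcohol may ionise during the acidic CO stage. The fallback uses known reactions run separately and closes the lactone by a radical instead of by palladium. It sets out from 17: the palladium/InI allenylation alone (Pd(dppf)Cl2, InI, THF–HMPA, slow addition, aqueous NH4Cl quench) should give macrocyclic alkynol 20, now isolated. PhSeC(O)Cl and pyridine then convert its hydroxyl into the Se-phenyl O-{(1R,2E,6E,9R,10S)-10-ethynyl-3-[(PMB-oxy)methyl]-9-(TBS-oxy)-7-[(TBS-oxy)methyl]cyclodeca-2,6-dien-1-yl} carbonoselenoate F1. Bu3SnH/AIBN in benzene at 80 °C generates the alkoxycarbonyl radical, whose 5-exo-dig addition to the ethynyl group followed by hydrogen transfer forms the same C11–C12 bond, and the route is rejoined at 21.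

Step 8. The stabilised carbanion may attack the α-oxygenated epoxide too slowly, the ethynyl group may isomerise to an allene under base, or the ketal may be lost on prolonged heating. The fallback builds the same lactone by intramolecular alkylation and sets out from 10. LiI/AcOH in THF at 0 °C opens the epoxide at its terminal carbon to the iodohydrin (2S,3S)-1-iodo-3-(MOP-oxy)pent-4-yn-2-ol F2. Esterification of its hydroxyl with (diethoxyphosphoryl)acetic acid (DCC, DMAP, CH2Cl2) gives (2S,3S)-1-iodo-3-(MOP-oxy)pent-4-yn-2-yl (diethoxyphosphoryl)acetate F3. K2CO3 in DMF then closes the ring by 5-exo-tet C-alkylation of the phosphonoacetate carbanion, and the route is rejoined at 11.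

Step 19. The secondary C8 hydroxyl may be acylated as well, or the lactone may migrate to O8 under basic conditions. The fallback replaces chemoselective acylation by protecting-group differentiation and sets out from 23. Pyridine-buffered HF·pyridine in THF at 0 °C for a short time removes only the primary allylic silyl ether to give {(3aS,4R,6E,10E,11aR)-6-(hydroxymethyl)-3-methylidene-2-oxo-4-(TBS-oxy)-2,3,3a,4,5,8,9,11a-octahydrocyclodeca[b]furan-10-yl}methyl acetate F4. Isobutyryl chloride/pyridine gives {(3aS,4R,6E,10E,11aR)-10-(acetoxymethyl)-3-methylidene-2-oxo-4-(TBS-oxy)-2,3,3a,4,5,8,9,11a-octahydrocyclodeca[b]furan-6-yl}methyl 2-methylpropanoate F5. HF·pyridine at rt then frees the C8 hydroxyl, and the route is rejoined at 25.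

**Further compounds**

F1 | step 15 | Se-phenyl O-{(1R,2E,6E,9R,10S)-10-ethynyl-3-[(PMB-oxy)methyl]-9-(TBS-oxy)-7-[(TBS-oxy)methyl]cyclodeca-2,6-dien-1-yl} carbonoselenoate | O=C([Se]c1ccccc1)O[C@@H]1/C=C(/COCc2ccc(OC)cc2)CC/C=C(/CO[Si](C)(C)C(C)(C)C)C[C@@H](O[Si](C)(C)C(C)(C)C)[C@H]1C#C
F2 | step 8 | (2S,3S)-1-iodo-3-(MOP-oxy)pent-4-yn-2-ol | C#C[C@H](OC(C)(C)OC)[C@H](O)CI
F3 | step 8 | (2S,3S)-1-iodo-3-(MOP-oxy)pent-4-yn-2-yl (diethoxyphosphoryl)acetate | C#C[C@H](OC(C)(C)OC)[C@H](OC(=O)CP(=O)(OCC)OCC)CI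
F4 | step 19 | {(3aS,4R,6E,10E,11aR)-6-(hydroxymethyl)-3-methylidene-2-oxo-4-(TBS-oxy)-2,3,3a,4,5,8,9,11a-octahydrocyclodeca[b]furan-10-yl}methyl acetate | C=C1C(=O)O[C@@H]2/C=C(/COC(C)=O)CC/C=C(/CO)C[C@@H](O[Si](C)(C)C(C)(C)C)[C@@H]12
F5 | step 19 | {(3aS,4R,6E,10E,11aR)-10-(acetoxymethyl)-3-methylidene-2-oxo-4-(TBS-oxy)-2,3,3a,4,5,8,9,11a-octahydrocyclodeca[b]furan-6-yl}methyl 2-methylpropanoate | C=C1C(=O)O[C@@H]2/C=C(/COC(C)=O)CC/C=C(/COC(=O)C(C)C)C[C@@H](O[Si](C)(C)C(C)(C)C)[C@@H]12
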